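The rate constants are assumed; no experiment stands behind them.

Read at 40 s, each flask shows the share of Je in Je plus Jf, both as fractions of the charge.

    Jb → Jc (k1 = 0.260 /s)
    Jc → Jd (k2 = 0.0752 /s)
    Jd → Je (k3 = 0.0377 /s)
    Ja + Jd → Jf (k4 = 0.544 /M/s)
    Ja → Jb (k5 = 0.0940 /s)

| setting | noon | spring | winter | summer | autumn |
|---|---|---|---|---|---|
| Ja | 0.010 M | 0.030 M | 0.10 M | 0.25 M | 0.80 M |
| time | 40 s | 40 s | 40 s | 40 s | 40 s |

- share of Je in all that became Je or Jf for noon, spring, winter, summer, autumn, in this order
- the shape of the row from first to last (hardly changes / rises all the way / rises, then falls / falls, then rises / falls all the way)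

- percent here means Ja units held: one Jf counts as two
- "hardly changes" means that all values lie within two and a half points (for a concentration: within two and a half percent of the largest)
- run time (noon): 40 s

**Jf ceiling.** Jd goes to Je or, meeting Ja, to Jf, so Jf depends on how much Ja survives until Jd arrives. Step 5 by itself gives Ja a half-life of 7.4 s in noon, and I reckon the decay of Ja by that step. Each stage before Jd then passes on its constant over that constant plus 0.0940 /s: 0.734 for Jb and 0.444 for Jc. Ja's own stage gives half, which cancels the two Ja units in one Jf. Jd contributes a time of 7.59 s. Multiplying these by 0.544 /M/s and the charge gives the Jf ceiling, the fraction of the charge ending as Jf if step 4 drains neither Ja nor Jd: in noon, 1.35 %.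

**Noon bracket.** The half-life of Ja is shorter than 40 s, so I take Jf at its ceiling. With instant early stages, Je in noon reaches 77.9 %, which gives an upper end of 98.3 %. I put the mean delay of the early stages at about 27.8 s, so my estimate of Je in noon is 36.9 %, and the lower end is 96.5 %. Both ends hold Jf at its ceiling, so this bracket is an estimate, not a strict bound on the share.

**Autumn bracket.** The ceiling grows with the charge to 108 % in autumn, above the whole charge, so there it is no real amount of Jf. The same two Je values then give a rough range of 25.5 % to 41.9 %. Both ends of this reckoning fall as the charge rises.

**The forecast.** It gives 96.8 %, 91.3 %, 77 %, 61 % and 40 %, shape falls all the way, holding that “the Je share still falls at every step”. Its noon value lies inside my bracket, and so does its autumn value.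

**The flask.** The simulation gives 96.9 %, 91.4 %, 77.7 %, 61.7 % and 41.4 %, shape falls all the way.

**Late Je.** After 400 s, noon holds Jf 1.31 %, under its ceiling of 1.35 %, and autumn holds Jf 35.6 %, under 108 %. In autumn, reading at 40 s instead of ten times as long lowers the share by 23 percentage points, from 64.4 % to 41.4 %. That is the largest single effect but not the main reason, being 39 % of the gap to a pure Je share. After 400 s, autumn holds Je 64.4 % and Jf 35.6 %.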